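**Plan**

1. Ring C of the target holds C3 (the enol carbon) next to C4 (the carbonyl), two adjacent carbons that are both carbonyl-derived, i.e. a masked 1,2-dione. C3–C4 is therefore cut first, as an acyl-anion/aldehyde union of two formyl groups tethered through O1 and C2.
2. The next cuts are O1–C2 (aryl ether, back to a salicylaldehyde and a mandelate), the ring-A formyl C–C bond and the 4'-O–prenyl bond.
3. Forward: ring A is built from 5-bromovanillin (methyl moved to the central oxygen, CHO to OH, Br to OH, ortho-formylation). Ring B arrives as O-prenylated methyl 4-hydroxymandelate, and the two are joined at O1–C2 by Mitsunobu etherification.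
4. Reduction and double oxidation give the dialdehyde. Ring C then closes at C3–C4 by carbene-catalysed crossed benzoin, and oxidation with tautomerisation followed by MOM cleavage gives the flavonol.
5. Stereochemistry: the target is achiral. C2 and C3 of the intermediates are racemic and disappear when the acyloin is oxidised to the enolised dione.

Key step: step 12

Assumption: the target has no stereocentre and its only non-ring C=C carries two identical methyl groups, so "single enantiomer" is read as the achiral compound as drawn; chiral intermediates are made and used as racemates.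

**Route**

Step 1
Reactants: 1 5-bromovanillin
Product: 2 3-bromo-4,5-dihydroxybenzaldehyde
Conditions: AlCl3, pyridine, CH2Cl2, reflux; then aq. HCl
Reagents that add atoms: none
Why: Lewis-acid demethylation of an ortho-hydroxyaryl methyl ether; the aluminium phenoxide chelate activates only the neighbouring OMe, so the aldehyde and bromide should be untouched.

Step 2
Reactants: 2 3-bromo-4,5-dihydroxybenzaldehyde
Product: 3 3-bromo-5-hydroxy-4-methoxybenzaldehyde
Conditions: MeI (1.05 equiv), Li2CO3, DMF, 40 °C
Reagents that add atoms: iodomethane, CI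
Why: Williamson methylation under a weak base; the 4-OH (para to CHO, ortho to Br) is much the more acidic, so only its phenoxide should form and be alkylated.

Step 3
Reactants: 3 3-bromo-5-hydroxy-4-methoxybenzaldehyde
Product: 4 3-bromo-4-methoxy-5-(methoxymethoxy)benzaldehyde
Conditions: MOMCl, i-Pr2NEt, CH2Cl2, 0 °C to rt
Reagents that add atoms: chloromethyl methyl ether, COCCl
Why: Standard O-alkylation of a phenol to its MOM acetal, which masks the future 7-OH through the base, hydride and oxidation steps ahead.

Step 4
Reactants: 4 3-bromo-4-methoxy-5-(methoxymethoxy)benzaldehyde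
Product: 6 3-bromo-4-methoxy-5-(methoxymethoxy)phenol, via aryl formate 5 (not isolated)
Conditions: mCPBA, CH2Cl2, rt; then K2CO3 (cat.), MeOH, rt
Reagents that add atoms: 3-chloroperoxybenzoic acid, OOC(=O)c1cccc(Cl)c1
Why: Baeyer–Villiger oxidation of a benzaldehyde whose para-methoxy group favours aryl migration, followed by methanolysis of the formate, turns the formyl carbon into the future 5-oxygen.

Step 5
Reactants: 6 3-bromo-4-methoxy-5-(methoxymethoxy)phenol
Product: 7 1-bromo-2-methoxy-3,5-bis(methoxymethoxy)benzene
Conditions: MOMCl, i-Pr2NEt, CH2Cl2, 0 °C to rt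
Reagents that add atoms: chloromethyl methyl ether, COCCl
Why: Second MOM etherification of a phenol, protecting the future 5-OH with a small group that should hinder the later formyl group as little as possible.

Step 6
Reactants: 7 1-bromo-2-methoxy-3,5-bis(methoxymethoxy)benzene
Product: 8 2-methoxy-3,5-bis(methoxymethoxy)phenol
Conditions: Pd2(dba)3 (2 mol%), t-BuXPhos (8 mol%), KOH, 1,4-dioxane/H2O, 100 °C; then pH 6 buffer
Reagents that add atoms: potassium hydroxide, [K+].[OH-]
Why: Palladium-catalysed hydroxylation of an aryl bromide with hydroxide (C–O cross-coupling) tolerates electron-rich, ortho-substituted bromides, and MOM ethers are stable to hot aqueous base.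

Step 7
Reactants: 8 2-methoxy-3,5-bis(methoxymethoxy)phenol
Product: 10 2-hydroxy-3-methoxy-4,6-bis(methoxymethoxy)benzaldehyde, via salicyl alcohol 9 (not isolated)
Conditions: MgCl2, Et3N, (CH2O)n, MeCN, reflux
Reagents that add atoms: paraformaldehyde (as formaldehyde), C=O
Why: Magnesium-mediated ortho-specific formylation of a phenol (Casnati–Skattebøl type): the magnesium phenoxide delivers formaldehyde to the only free ortho carbon, and the hydroxymethyl intermediate is oxidised by hydride transfer to a second formaldehyde, so the site between the two MOM ethers should stay unsubstituted.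

Step 8
Reactants: 11 methyl 4-hydroxymandelate (racemic); 12 prenyl bromide
Product: 13 methyl 2-hydroxy-2-[4-(3-methylbut-2-en-1-yloxy)phenyl]acetate (racemic)
Conditions: K2CO3, acetone, reflux
Reagents that add atoms: none
Why: Williamson etherification; carbonate deprotonates only the phenol, so the secondary alcohol should remain free for the next step.

Step 9
Reactants: 10 2-hydroxy-3-methoxy-4,6-bis(methoxymethoxy)benzaldehyde; 13 methyl 2-hydroxy-2-[4-(3-methylbut-2-en-1-yloxy)phenyl]acetate
Product: 14 methyl 2-[2-formyl-6-methoxy-3,5-bis(methoxymethoxy)phenoxy]-2-[4-(3-methylbut-2-en-1-yloxy)phenyl]acetate (racemic)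
Conditions: PPh3, DIAD, THF, 0 °C to rt
Reagents that add atoms: none
Why: Mitsunobu etherification; the acidic, hydrogen-bonded salicylaldehyde OH is a suitable pronucleophile, the mandelate carbinol is activated for displacement, and the neutral conditions avoid aldol closure onto the formyl group (the configuration at the new O1–C2 centre is irrelevant).

Step 10
Reactants: 14 methyl 2-[2-formyl-6-methoxy-3,5-bis(methoxymethoxy)phenoxy]-2-[4-(3-methylbut-2-en-1-yloxy)phenyl]acetate
Product: 15 2-[2-(hydroxymethyl)-6-methoxy-3,5-bis(methoxymethoxy)phenoxy]-2-[4-(3-methylbut-2-en-1-yloxy)phenyl]ethan-1-ol (racemic)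
Conditions: LiAlH4, THF, 0 °C; aq. NaOH work-up
Reagents that add atoms: none
Why: Hydride reduction of ester and aldehyde together, chosen because no reagent would take the ester to the aldehyde while sparing the aryl aldehyde; acetals, aryl ethers and the alkene are inert.

Step 11
Reactants: 15 2-[2-(hydroxymethyl)-6-methoxy-3,5-bis(methoxymethoxy)phenoxy]-2-[4-(3-methylbut-2-en-1-yloxy)phenyl]ethan-1-ol
Product: 16 2-[2-formyl-6-methoxy-3,5-bis(methoxymethoxy)phenoxy]-2-[4-(3-methylbut-2-en-1-yloxy)phenyl]acetaldehyde (racemic)
Conditions: Dess–Martin periodinane (2.5 equiv), NaHCO3, CH2Cl2, 0 °C to rt; used crude at once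
Reagents that add atoms: none
Why: Dess–Martin oxidation of both primary alcohols under buffered, non-basic conditions should give the dialdehyde without enolising the labile α-aryloxy-α-aryl aldehyde.

Step 12
Reactants: 16 2-[2-formyl-6-methoxy-3,5-bis(methoxymethoxy)phenoxy]-2-[4-(3-methylbut-2-en-1-yloxy)phenyl]acetaldehyde
Product: 17 trans-3-hydroxy-8-methoxy-5,7-bis(methoxymethoxy)-2-[4-(3-methylbut-2-en-1-yloxy)phenyl]chroman-4-one (racemic)
Conditions: 2-(pentafluorophenyl)-6,7-dihydro-5H-pyrrolo[2,1-c][1,2,4]triazol-2-ium tetrafluoroborate (15 mol%), i-Pr2NEt (15 mol%), toluene (0.02 M), rt, Ar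
Reagents that add atoms: none
Why: The carbene freed from the triazolium salt adds to one formyl group, proton transfer gives the Breslow enaminol (an acyl-anion equivalent), this adds to the second formyl group and the carbene is expelled from the acyloin; this is the NHC-catalysed intramolecular crossed benzoin reaction, closest to the known carbene-catalysed cyclisations of tethered dialdehydes and of 2-(2-oxoalkoxy)benzaldehydes to 3-hydroxychroman-4-ones. Ring C closes 6-exo-trig across the O1–C2 tether with formation of C3–C4. The new C3 carbinol centre is set relative to C2 by the substrate, the C2 aryl group lying pseudo-equatorial in a chair-like closure and the acyloin being free to equilibrate through its enediol to the diequatorial 2,3-trans isomer; neither centre survives step 13. Which formyl group acts as donor does not matter, because the regioisomeric 4-hydroxychroman-3-one would be oxidised to the same 3,4-dione. The step does need cyclisation to outrun intermolecular benzoin, amine-induced aldol closure through the acidic C2–H, and loss of the aryloxide from a side-chain Breslow intermediate; the six-atom tether and high dilution secure the first, and the acidic N-C6F5 triazolium, which a catalytic amount of tertiary amine deprotonates at rt, keeps the medium weakly basic to limit the other two.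

Step 13
Reactants: 17 trans-3-hydroxy-8-methoxy-5,7-bis(methoxymethoxy)-2-[4-(3-methylbut-2-en-1-yloxy)phenyl]chroman-4-one
Product: 19 3-hydroxy-8-methoxy-5,7-bis(methoxymethoxy)-2-[4-(3-methylbut-2-en-1-yloxy)phenyl]-4H-chromen-4-one, via chromane-3,4-dione 18 (not isolated)
Conditions: Dess–Martin periodinane (1.2 equiv), NaHCO3, CH2Cl2, 0 °C to rt
Reagents that add atoms: none
Why: Dess–Martin oxidation of an acyloin to the 1,2-dione, which should tautomerise through C2–H to the conjugated, hydrogen-bonded 3-hydroxy-4-pyranone, erasing both racemic centres.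

Step 14
Reactants: 19 3-hydroxy-8-methoxy-5,7-bis(methoxymethoxy)-2-[4-(3-methylbut-2-en-1-yloxy)phenyl]-4H-chromen-4-one
Product: 20 3,5,7-trihydroxy-8-methoxy-4'-prenyloxyflavone
Conditions: HCl (1 M in MeOH), MeOH–THF, rt to 35 °C, monitored; NaHCO3 quench
Reagents that add atoms: none
Why: Acid-catalysed acetal methanolysis of the aryl MOM ethers; the peri 5-O-MOM and the 7-O-MOM on the electron-poor chromone should cleave under dilute acid mild enough to leave the allylic aryl ether intact.

**Compound list**

1 | 5-bromovanillin (3-bromo-4-hydroxy-5-methoxybenzaldehyde) | COc1cc(C=O)cc(Br)c1O | starting material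
2 | 3-bromo-4,5-dihydroxybenzaldehyde | O=Cc1cc(O)c(O)c(Br)c1 | intermediate
3 | 3-bromo-5-hydroxy-4-methoxybenzaldehyde | COc1c(O)cc(C=O)cc1Br | intermediate
4 | 3-bromo-4-methoxy-5-(methoxymethoxy)benzaldehyde | COCOc1cc(C=O)cc(Br)c1OC | intermediate
5 | 3-bromo-4-methoxy-5-(methoxymethoxy)phenyl formate (not isolated) | COCOc1cc(OC=O)cc(Br)c1OC | intermediate
6 | 3-bromo-4-methoxy-5-(methoxymethoxy)phenol | COCOc1cc(O)cc(Br)c1OC | intermediate
7 | 1-bromo-2-methoxy-3,5-bis(methoxymethoxy)benzene | COCOc1cc(Br)c(OC)c(OCOC)c1 | intermediate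
8 | 2-methoxy-3,5-bis(methoxymethoxy)phenol | COCOc1cc(O)c(OC)c(OCOC)c1 | intermediate
9 | 2-(hydroxymethyl)-6-methoxy-3,5-bis(methoxymethoxy)phenol (not isolated) | COCOc1cc(OCOC)c(CO)c(O)c1OC | intermediate
10 | 2-hydroxy-3-methoxy-4,6-bis(methoxymethoxy)benzaldehyde | COCOc1cc(OCOC)c(C=O)c(O)c1OC | intermediate
11 | methyl 4-hydroxymandelate (racemic) | COC(=O)C(O)c1ccc(O)cc1 | starting material
12 | prenyl bromide (1-bromo-3-methylbut-2-ene) | CC(C)=CCBr | starting material
13 | methyl 2-hydroxy-2-[4-(3-methylbut-2-en-1-yloxy)phenyl]acetate (racemic) | COC(=O)C(O)c1ccc(OCC=C(C)C)cc1 | intermediate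
14 | methyl 2-[2-formyl-6-methoxy-3,5-bis(methoxymethoxy)phenoxy]-2-[4-(3-methylbut-2-en-1-yloxy)phenyl]acetate (racemic) | COC(=O)C(Oc1c(C=O)c(OCOC)cc(OCOC)c1OC)c1ccc(OCC=C(C)C)cc1 | intermediate
15 | 2-[2-(hydroxymethyl)-6-methoxy-3,5-bis(methoxymethoxy)phenoxy]-2-[4-(3-methylbut-2-en-1-yloxy)phenyl]ethan-1-ol (racemic) | OCC(Oc1c(CO)c(OCOC)cc(OCOC)c1OC)c1ccc(OCC=C(C)C)cc1 | intermediate
16 | 2-[2-formyl-6-methoxy-3,5-bis(methoxymethoxy)phenoxy]-2-[4-(3-methylbut-2-en-1-yloxy)phenyl]acetaldehyde (racemic) | O=CC(Oc1c(C=O)c(OCOC)cc(OCOC)c1OC)c1ccc(OCC=C(C)C)cc1 | intermediate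
17 | trans-3-hydroxy-8-methoxy-5,7-bis(methoxymethoxy)-2-[4-(3-methylbut-2-en-1-yloxy)phenyl]chroman-4-one (racemic, 2R*,3R*; the 2S,3S enantiomer is drawn) | O=C1c2c(OCOC)cc(OCOC)c(OC)c2O[C@@H](c2ccc(OCC=C(C)C)cc2)[C@@H]1O | intermediate
18 | 8-methoxy-5,7-bis(methoxymethoxy)-2-[4-(3-methylbut-2-en-1-yloxy)phenyl]chromane-3,4-dione (racemic, not isolated) | O=C1C(=O)c2c(OCOC)cc(OCOC)c(OC)c2OC1c1ccc(OCC=C(C)C)cc1 | intermediate
19 | 3-hydroxy-8-methoxy-5,7-bis(methoxymethoxy)-2-[4-(3-methylbut-2-en-1-yloxy)phenyl]-4H-chromen-4-one | COCOc1cc(OCOC)c2c(=O)c(O)c(-c3ccc(OCC=C(C)C)cc3)oc2c1OC | intermediate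
20 | 3,5,7-trihydroxy-8-methoxy-4'-prenyloxyflavone | COc1c(O)cc(O)c2c(=O)c(O)c(-c3ccc(OCC=C(C)C)cc3)oc12 | target

**Step count**

Total: 14 steps. Longest linear sequence: 13 steps (steps 1–7 and 9–14, from 5-bromovanillin); step 8 is the one-step side branch.

**Steps most likely to fail**

Step 12. The di-ortho-oxygenated aryl aldehyde may resist Breslow formation. If the side-chain aldehyde becomes the donor instead, its enaminol may expel the aryloxide (redox cleavage of the tether) rather than cyclise. Amine-induced aldol closure through C2–H may also compete. The fallback closes ring C at O1–C2 by the Algar–Flynn–Oyamada sequence; it sets out from 10 (with 12 for ring B) and returns at 19. MeMgBr (2.2 equiv, THF, 0 °C) should add to 10 to give 1-[2-hydroxy-3-methoxy-4,6-bis(methoxymethoxy)phenyl]ethan-1-ol F1, and MnO2 in CH2Cl2 should oxidise this to 1-[2-hydroxy-3-methoxy-4,6-bis(methoxymethoxy)phenyl]ethan-1-one F2. Commercial 4-hydroxybenzaldehyde and 12 (K2CO3, acetone) would give 4-(3-methylbut-2-en-1-yloxy)benzaldehyde F3. Claisen–Schmidt condensation of F2 with F3 (KOH, EtOH) should give (E)-1-[2-hydroxy-3-methoxy-4,6-bis(methoxymethoxy)phenyl]-3-[4-(3-methylbut-2-en-1-yloxy)phenyl]prop-2-en-1-one F4. Alkaline hydrogen peroxide (NaOH, MeOH, 0 °C to rt), which does not attack the isolated prenyl alkene, should then convert F4 into 19.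

Step 14. The acid needed for the 7-O-MOM group may also ionise the prenyl ether, with loss or migration of the prenyl group. The fallback replaces protic solvolysis by silyl transfer; it sets out from 19 and returns at 20. TMSOTf with 2,2'-bipyridyl in MeCN at 0 °C should exchange both aryl MOM acetals and silylate the 3-OH to give 8-methoxy-2-[4-(3-methylbut-2-en-1-yloxy)phenyl]-3,5,7-tris(trimethylsilyloxy)-4H-chromen-4-one F5, which K2CO3 in aqueous MeOH at rt should desilylate to 20 without exposing the allylic ether to free acid.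

Step 9. Displacement at the secondary mandelate carbon by a di-ortho-substituted, hydrogen-bonded phenol may be slow, so that the activated alcohol is consumed by the hydrazide or by elimination. The fallback is an SN2 alkylation with an α-bromo ester; it sets out from 13 and 10 and returns at 14. CBr4/PPh3 (CH2Cl2, 0 °C) should convert 13 into methyl 2-bromo-2-[4-(3-methylbut-2-en-1-yloxy)phenyl]acetate F6, and K2CO3 in acetone at rt should alkylate the phenoxide of 10 with F6 to give 14; the temperature is kept low to avoid base-induced aldol closure onto the formyl group.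

**Further compounds**

F1 | step 12 | 1-[2-hydroxy-3-methoxy-4,6-bis(methoxymethoxy)phenyl]ethan-1-ol (racemic) | CC(O)c1c(O)c(OC)c(OCOC)cc1OCOC
F2 | step 12 | 1-[2-hydroxy-3-methoxy-4,6-bis(methoxymethoxy)phenyl]ethan-1-one | CC(=O)c1c(O)c(OC)c(OCOC)cc1OCOC
F3 | step 12 | 4-(3-methylbut-2-en-1-yloxy)benzaldehyde | O=Cc1ccc(OCC=C(C)C)cc1
F4 | step 12 | (E)-1-[2-hydroxy-3-methoxy-4,6-bis(methoxymethoxy)phenyl]-3-[4-(3-methylbut-2-en-1-yloxy)phenyl]prop-2-en-1-one | O=C(/C=C/c1ccc(OCC=C(C)C)cc1)c1c(O)c(OC)c(OCOC)cc1OCOC
F5 | step 14 | 8-methoxy-2-[4-(3-methylbut-2-en-1-yloxy)phenyl]-3,5,7-tris(trimethylsilyloxy)-4H-chromen-4-one | COc1c(O[Si](C)(C)C)cc(O[Si](C)(C)C)c2c(=O)c(O[Si](C)(C)C)c(-c3ccc(OCC=C(C)C)cc3)oc12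
F6 | step 9 | methyl 2-bromo-2-[4-(3-methylbut-2-en-1-yloxy)phenyl]acetate (racemic) | COC(=O)C(Br)c1ccc(OCC=C(C)C)cc1
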